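**Plan**

Numbering follows the heptane chain: C1 carries ring A and the ring oxygen, C3 the hydroxyl, C5 the second O–CH, and C6–C7 lead to ring B.
Cuts, in retrosynthetic order: C1–H and C1–ring A (back to a δ-lactone with C1 as carbonyl), then C2–C3 inside that lactone, then the C5–O ester bond, then C4–C5 (allyl onto a C5 aldehyde).
Forward: ring B with C7–C6–C5 comes from dihydroferulic acid, allylation adds C4 and C3, bromoacetate brings C1 and C2, the SmI2 Reformatsky reaction closes the only new ring as a lactone, and ring A is put on C1 last.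
Stereochemistry: C5 by reagent-controlled Brown allylboration; C3 from C5 through the samarium chelate; C1 from C3 and C5 by axial hydride delivery to the cyclic oxocarbenium ion.
Enabling feature: on the tetrahydropyran the C3 hydroxyl is axial and trans to the equatorial arylethyl arm on C5, and C1 is an oxygen-bearing ring carbon that can be carried as a lactone carbonyl. This is the pattern that a chelated closure of a C5 bromoacetate onto a C3 aldehyde delivers.

Key step: step 6

Remark: the target SMILES is read as the (2S,4S,6S) isomer (ring A and the arylethyl arm cis and equatorial, the hydroxyl axial and trans to both). The allylborane of step 3 is specified by its source, (−)-α-pinene, because the sign quoted for the B-allyl reagent itself is not uniform.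

**Route**

Step 1
Reactants: 1 3-(4-hydroxy-3-methoxyphenyl)propanoic acid
Product: 2 benzyl 3-[4-(benzyloxy)-3-methoxyphenyl]propanoate
Conditions: BnBr (2.4 equiv), K2CO3, DMF, 60 °C
Reagents that add atoms: benzyl bromide, BrCc1ccccc1
Why: Williamson etherification of the phenoxide and SN2 esterification of the carboxylate run together under K2CO3 in DMF, so one operation masks the ring B phenol and turns the acid into a reducible ester.

Step 2
Reactants: 2 benzyl 3-[4-(benzyloxy)-3-methoxyphenyl]propanoate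
Product: 4 3-[4-(benzyloxy)-3-methoxyphenyl]propanal, via aluminium hemiacetal 3 (not isolated)
Conditions: i-Bu2AlH (1.05 equiv), CH2Cl2, −78 °C; then MeOH, aq KNaC4H4O6 (potassium sodium tartrate)
Reagents that add atoms: none
Why: Partial ester reduction with i-Bu2AlH, in which the tetrahedral aluminium hemiacetal 3 persists at −78 °C and releases the aldehyde only on work-up, out of reach of further hydride.

Step 3
Reactants: 4 3-[4-(benzyloxy)-3-methoxyphenyl]propanal
Product: 6 (3S)-1-[4-(benzyloxy)-3-methoxyphenyl]hex-5-en-3-ol, via borinate ester 5 (not isolated)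
Conditions: CH2=CHCH2MgBr, (+)-Ipc2BOMe [from (−)-α-pinene], Et2O, −78 to 25 °C; then 4, −78 °C; then NaOH, H2O2, 25 °C
Reagents that add atoms: allylmagnesium bromide, C=CC[Mg]Br (its allyl group, passed on through the B-allylborane)
Why: Brown asymmetric allylboration, in which the B-allyl reagent with isopinocampheyl groups from (−)-α-pinene delivers allyl through a chair six-membered transition state to the Re face of the unbranched aldehyde, setting C5 as S (allyl outranks the arylethyl arm), after which alkaline H2O2 frees the alcohol from borinate 5.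

Step 4
Reactants: 6 (3S)-1-[4-(benzyloxy)-3-methoxyphenyl]hex-5-en-3-ol; 7 bromoacetyl bromide
Product: 8 (3S)-1-[4-(benzyloxy)-3-methoxyphenyl]hex-5-en-3-yl bromoacetate
Conditions: pyridine, CH2Cl2, −20 to 0 °C
Reagents that add atoms: none
Why: O-acylation of the secondary alcohol by the acid bromide with pyridine as acyl-transfer agent and HBr scavenger is fast at low temperature, outpaces N-alkylation of pyridine by the bromoacetate and leaves the C5 stereocentre untouched.

Step 5
Reactants: 8 (3S)-1-[4-(benzyloxy)-3-methoxyphenyl]hex-5-en-3-yl bromoacetate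
Product: 10 (3S)-5-[4-(benzyloxy)-3-methoxyphenyl]-1-oxopentan-3-yl bromoacetate, via vicinal diol 9 (not isolated)
Conditions: OsO4 (2 mol%), NaIO4 (4 equiv), 2,6-lutidine, dioxane/H2O 3:1, 25 °C; crude product used at once
Reagents that add atoms: osmium tetroxide, O=[Os](=O)(=O)=O (source of the aldehyde oxygen; reoxidised by sodium periodate, [Na+].[O-]I(=O)(=O)=O)
Why: Lemieux–Johnson oxidation, in which catalytic OsO4 dihydroxylates the terminal alkene to diol 9 and NaIO4 cleaves it in the same flask, while 2,6-lutidine buffers the medium so that the bromoacetate and the β-acyloxy aldehyde survive and the electron-rich arenes stay inert.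

Step 6
Reactants: 10 (3S)-5-[4-(benzyloxy)-3-methoxyphenyl]-1-oxopentan-3-yl bromoacetate
Product: 13 (4S,6S)-6-{2-[4-(benzyloxy)-3-methoxyphenyl]ethyl}-4-hydroxytetrahydro-2H-pyran-2-one, via samarium enolate 11 (not isolated), via samarium aldolate 12 (not isolated)
Conditions: SmI2 (2.2 equiv, 0.1 M), THF, −78 °C, slow addition of 10; then 0.1 M aq HCl
Reagents that add atoms: none
Why: Two equivalents of SmI2 (divalent samarium) cleave the C–Br bond by successive single-electron transfers and give the trivalent samarium ester enolate 11, whose carbon C2 adds to the C3 aldehyde to form the C2–C3 bond and aldolate 12; the closest known reaction type is the SmI2-promoted intramolecular Reformatsky reaction of β-(bromoacetoxy) aldehydes and ketones to β-hydroxy δ-lactones. The six-membered lactone ring (O, C1, C2, C3, C4, C5) closes in a 6-(enolendo)-exo-trig mode. The new C3 stereocentre is controlled by the C5 stereocentre through 1,3-induction: samarium bridges the enolate oxygen and the aldehyde oxygen, so the closure runs through a bicyclic chair-like chelate in which the C3–O bond must stand axial on the forming ring while the C5 arylethyl arm stays equatorial, which is the trans (4S,6S) arrangement. The step needs reduction of the α-bromo ester in preference to the aldehyde and ring closure faster than β-elimination of the acyloxy group; the far easier reduction of the α-halo ester, the temperature of −78 °C and the slow addition of 10 to an excess of SmI2 should secure this.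

Step 7
Reactants: 13 (4S,6S)-6-{2-[4-(benzyloxy)-3-methoxyphenyl]ethyl}-4-hydroxytetrahydro-2H-pyran-2-one
Product: 14 (4S,6S)-6-{2-[4-(benzyloxy)-3-methoxyphenyl]ethyl}-4-[(tert-butyldimethylsilyl)oxy]tetrahydro-2H-pyran-2-one
Conditions: TBSCl, imidazole, DMF, 25 °C
Reagents that add atoms: tert-butyldimethylsilyl chloride, CC(C)(C)[Si](C)(C)Cl
Why: Silyl ether formation under Corey conditions masks the C3 hydroxyl against the aryllithium of step 9, and imidazole is too weak a base to trigger β-elimination in the lactone.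

Step 8
Reactants: 15 4-bromo-2-methoxyphenol
Product: 16 1-(benzyloxy)-4-bromo-2-methoxybenzene
Conditions: BnBr, K2CO3, acetone, reflux
Reagents that add atoms: benzyl bromide, BrCc1ccccc1
Why: Williamson etherification gives a bromide fit for bromine–lithium exchange and puts on ring A the same benzyl mask as on ring B, so that one hydrogenolysis frees both phenols.

Step 9
Reactants: 14 (4S,6S)-6-{2-[4-(benzyloxy)-3-methoxyphenyl]ethyl}-4-[(tert-butyldimethylsilyl)oxy]tetrahydro-2H-pyran-2-one; 16 1-(benzyloxy)-4-bromo-2-methoxybenzene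
Product: 18 (4S,6S)-2-[4-(benzyloxy)-3-methoxyphenyl]-6-{2-[4-(benzyloxy)-3-methoxyphenyl]ethyl}-4-[(tert-butyldimethylsilyl)oxy]tetrahydro-2H-pyran-2-ol, via aryllithium 17 (not isolated)
Conditions: 16, n-BuLi, THF, −78 °C; then 14, THF, −78 °C; sat. aq NH4Cl at −78 °C
Reagents that add atoms: none
Why: Bromine–lithium exchange gives aryllithium 17, which adds once to the lactone carbonyl at −78 °C (1,2-addition, the lithium hemiketal alkoxide holding until the quench), so that C1 gains ring A and lactol 18 results as anomers in equilibrium with the open hydroxy ketone.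

Step 10
Reactants: 18 (4S,6S)-2-[4-(benzyloxy)-3-methoxyphenyl]-6-{2-[4-(benzyloxy)-3-methoxyphenyl]ethyl}-4-[(tert-butyldimethylsilyl)oxy]tetrahydro-2H-pyran-2-ol
Product: 20 (2S,4S,6S)-2-[4-(benzyloxy)-3-methoxyphenyl]-6-{2-[4-(benzyloxy)-3-methoxyphenyl]ethyl}-4-[(tert-butyldimethylsilyl)oxy]tetrahydro-2H-pyran, via oxocarbenium ion 19 (not isolated)
Conditions: Et3SiH, BF3·OEt2, CH2Cl2/MeCN, −78 to −40 °C
Reagents that add atoms: none
Why: Lewis-acid-promoted ionic hydrogenation of a lactol, in which BF3·OEt2 ionises 18 to the aryl-stabilised oxocarbenium ion 19, whose half-chair keeps the C5 arylethyl arm pseudo-equatorial and the C3 silyloxy group pseudo-axial, and Et3SiH adds along the axial trajectory so that ring A ends up equatorial and C1 is set as S (2,6-cis).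

Step 11
Reactants: 20 (2S,4S,6S)-2-[4-(benzyloxy)-3-methoxyphenyl]-6-{2-[4-(benzyloxy)-3-methoxyphenyl]ethyl}-4-[(tert-butyldimethylsilyl)oxy]tetrahydro-2H-pyran
Product: 21 (2S,4S,6S)-2-[4-(benzyloxy)-3-methoxyphenyl]-6-{2-[4-(benzyloxy)-3-methoxyphenyl]ethyl}tetrahydro-2H-pyran-4-ol
Conditions: Bu4NF, THF, 25 °C
Reagents that add atoms: none
Why: Fluoride-mediated desilylation, driven by the strong Si–F bond, frees the axial C3 hydroxyl without touching the benzyl ethers or any stereocentre.

Step 12
Reactants: 21 (2S,4S,6S)-2-[4-(benzyloxy)-3-methoxyphenyl]-6-{2-[4-(benzyloxy)-3-methoxyphenyl]ethyl}tetrahydro-2H-pyran-4-ol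
Product: 22 (2S,4S,6S)-2-(4-hydroxy-3-methoxyphenyl)-6-[2-(4-hydroxy-3-methoxyphenyl)ethyl]tetrahydro-2H-pyran-4-ol
Conditions: H2 (1 atm), 10% Pd/C, EtOAc, 25 °C, stopped when 21 is consumed
Reagents that add atoms: none
Why: Catalytic hydrogenolysis over Pd/C cleaves the two aryl benzyl ethers much faster than the hindered secondary benzylic C1–O bond of the ring, so short exposure in a non-acidic solvent should free both phenols and leave the tetrahydropyran intact.

**Compound list**

1 | 3-(4-hydroxy-3-methoxyphenyl)propanoic acid (dihydroferulic acid) | OC(=O)CCc1ccc(O)c(OC)c1 | starting material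
2 | benzyl 3-[4-(benzyloxy)-3-methoxyphenyl]propanoate | COc1cc(CCC(=O)OCc2ccccc2)ccc1OCc1ccccc1 | intermediate
3 | diisobutylaluminium alkoxide of the benzyl hemiacetal of 4 (aluminium hemiacetal) | COc1cc(CCC(OCc2ccccc2)O[Al](CC(C)C)CC(C)C)ccc1OCc1ccccc1 | intermediate
4 | 3-[4-(benzyloxy)-3-methoxyphenyl]propanal | COc1cc(CCC=O)ccc1OCc1ccccc1 | intermediate
5 | (3S)-1-[4-(benzyloxy)-3-methoxyphenyl]hex-5-en-3-yl diisopinocampheylborinate | COc1cc(CC[C@H](OB([C@@H]2[C@@H](C)[C@@H]3C[C@H](C2)C3(C)C)[C@@H]2[C@@H](C)[C@@H]3C[C@H](C2)C3(C)C)CC=C)ccc1OCc1ccccc1 | intermediate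
6 | (3S)-1-[4-(benzyloxy)-3-methoxyphenyl]hex-5-en-3-ol | COc1cc(CC[C@H](O)CC=C)ccc1OCc1ccccc1 | intermediate
7 | bromoacetyl bromide | BrCC(Br)=O | starting material
8 | (3S)-1-[4-(benzyloxy)-3-methoxyphenyl]hex-5-en-3-yl bromoacetate | COc1cc(CC[C@H](OC(=O)CBr)CC=C)ccc1OCc1ccccc1 | intermediate
9 | (3S)-1-[4-(benzyloxy)-3-methoxyphenyl]-5,6-dihydroxyhexan-3-yl bromoacetate (both epimers at the new carbinol) | COc1cc(CC[C@H](OC(=O)CBr)CC(O)CO)ccc1OCc1ccccc1 | intermediate
10 | (3S)-5-[4-(benzyloxy)-3-methoxyphenyl]-1-oxopentan-3-yl bromoacetate | COc1cc(CC[C@H](OC(=O)CBr)CC=O)ccc1OCc1ccccc1 | intermediate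
11 | trivalent samarium ester enolate of 10 (diiodosamarium ketene acetal) | COc1cc(CC[C@H](OC(=C)O[Sm](I)I)CC=O)ccc1OCc1ccccc1 | intermediate
12 | diiodosamarium alkoxide of 13 (samarium aldolate) | COc1cc(CC[C@H]2C[C@H](O[Sm](I)I)CC(=O)O2)ccc1OCc1ccccc1 | intermediate
13 | (4S,6S)-6-{2-[4-(benzyloxy)-3-methoxyphenyl]ethyl}-4-hydroxytetrahydro-2H-pyran-2-one (trans lactone) | COc1cc(CC[C@H]2C[C@H](O)CC(=O)O2)ccc1OCc1ccccc1 | intermediate
14 | (4S,6S)-6-{2-[4-(benzyloxy)-3-methoxyphenyl]ethyl}-4-[(tert-butyldimethylsilyl)oxy]tetrahydro-2H-pyran-2-one | COc1cc(CC[C@H]2C[C@H](O[Si](C)(C)C(C)(C)C)CC(=O)O2)ccc1OCc1ccccc1 | intermediate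
15 | 4-bromo-2-methoxyphenol | COc1cc(Br)ccc1O | starting material
16 | 1-(benzyloxy)-4-bromo-2-methoxybenzene | COc1cc(Br)ccc1OCc1ccccc1 | intermediate
17 | [4-(benzyloxy)-3-methoxyphenyl]lithium | COc1cc([Li])ccc1OCc1ccccc1 | intermediate
18 | (4S,6S)-2-[4-(benzyloxy)-3-methoxyphenyl]-6-{2-[4-(benzyloxy)-3-methoxyphenyl]ethyl}-4-[(tert-butyldimethylsilyl)oxy]tetrahydro-2H-pyran-2-ol (anomers, in equilibrium with the open hydroxy ketone) | COc1cc(CC[C@H]2C[C@H](O[Si](C)(C)C(C)(C)C)CC(O)(c3ccc(OCc4ccccc4)c(OC)c3)O2)ccc1OCc1ccccc1 | intermediate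
19 | 2-aryl oxocarbenium ion derived from 18 | COc1cc(CC[C@H]2C[C@H](O[Si](C)(C)C(C)(C)C)CC(c3ccc(OCc4ccccc4)c(OC)c3)=[O+]2)ccc1OCc1ccccc1 | intermediate
20 | (2S,4S,6S)-2-[4-(benzyloxy)-3-methoxyphenyl]-6-{2-[4-(benzyloxy)-3-methoxyphenyl]ethyl}-4-[(tert-butyldimethylsilyl)oxy]tetrahydro-2H-pyran | COc1cc(CC[C@H]2C[C@H](O[Si](C)(C)C(C)(C)C)C[C@@H](c3ccc(OCc4ccccc4)c(OC)c3)O2)ccc1OCc1ccccc1 | intermediate
21 | (2S,4S,6S)-2-[4-(benzyloxy)-3-methoxyphenyl]-6-{2-[4-(benzyloxy)-3-methoxyphenyl]ethyl}tetrahydro-2H-pyran-4-ol | COc1cc(CC[C@H]2C[C@H](O)C[C@@H](c3ccc(OCc4ccccc4)c(OC)c3)O2)ccc1OCc1ccccc1 | intermediate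
22 | (2S,4S,6S)-2-(4-hydroxy-3-methoxyphenyl)-6-[2-(4-hydroxy-3-methoxyphenyl)ethyl]tetrahydro-2H-pyran-4-ol | COc1cc(CC[C@H]2C[C@H](O)C[C@@H](c3ccc(O)c(OC)c3)O2)ccc1O | target

**Step count**

Total: 12 steps. Longest linear sequence: 11 steps (steps 1 to 7 and 9 to 12); step 8 is a one-step branch.

**Steps most likely to fail**

Step 5. The β-(bromoacetoxy) aldehyde may lose bromoacetic acid by E1cB elimination in the buffered aqueous medium or on silica, and the α-bromo ester may be attacked by the amine base. The fallback sets out from 6 and cleaves the alkene before the ester is made. OsO4/NaIO4 on the free alcohol should give (3S)-5-[4-(benzyloxy)-3-methoxyphenyl]-3-hydroxypentanal F1. This is masked at once with HC(OMe)3 and pyridinium p-toluenesulfonate in MeOH as (3S)-1-[4-(benzyloxy)-3-methoxyphenyl]-5,5-dimethoxypentan-3-ol F2. Bromoacetylation as in step 4 then gives (3S)-1-[4-(benzyloxy)-3-methoxyphenyl]-5,5-dimethoxypentan-3-yl bromoacetate F3. Wet CF3CO2H in CH2Cl2 at 0 °C unmasks the aldehyde under acid, never under base, and the route is rejoined at 10 immediately before the samarium step.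

Step 6. The 1,3-induction may be incomplete if part of the closure escapes the chelate, and the aldehyde may be reduced or pinacol-coupled by divalent samarium before the enolate closes. The fallback sets out from 6 and builds the same trans lactone by substrate-controlled epoxidation. Acryloyl chloride and Et3N give (3S)-1-[4-(benzyloxy)-3-methoxyphenyl]hex-5-en-3-yl prop-2-enoate F4. Ring-closing metathesis with the second-generation Grubbs catalyst RuCl2(=CHPh)(H2IMes)(PCy3) in CH2Cl2 at 40 °C gives (6S)-6-{2-[4-(benzyloxy)-3-methoxyphenyl]ethyl}-5,6-dihydro-2H-pyran-2-one F5. Alkaline H2O2 in MeOH at 0 °C should epoxidise it anti to the C5 side chain to the trans-3,4-epoxy lactone F6. Reductive opening at the α-carbon with PhSeH, made from (PhSe)2 and NaBH4 in EtOH/AcOH, leaves the C3–O bond in place, and the route is rejoined at 13.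

Step 9. The lithium hemiketal may collapse early to the aryl ketone and take up a second aryllithium, or the lactone may be enolised and lose the silyloxy group by β-elimination. The fallback sets out from 14 and opens the lactone with MeNH(OMe)·HCl and Me3Al to (3S,5S)-7-[4-(benzyloxy)-3-methoxyphenyl]-3-[(tert-butyldimethylsilyl)oxy]-5-hydroxy-N-methoxy-N-methylheptanamide F7. Et3SiCl and imidazole convert it into the 5-triethylsilyl ether F8. Aryllithium 17 then stops cleanly at (3S,5S)-1,7-bis[4-(benzyloxy)-3-methoxyphenyl]-3-[(tert-butyldimethylsilyl)oxy]-5-[(triethylsilyl)oxy]heptan-1-one F9, because the Weinreb chelate cannot over-add. Reductive etherification with Et3SiH and BiBr3 in MeCN closes the ring through the same oxocarbenium ion 19, and the route is rejoined at 20.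

**Further compounds**

F1 | step 5 | (3S)-5-[4-(benzyloxy)-3-methoxyphenyl]-3-hydroxypentanal | COc1cc(CC[C@H](O)CC=O)ccc1OCc1ccccc1
F2 | step 5 | (3S)-1-[4-(benzyloxy)-3-methoxyphenyl]-5,5-dimethoxypentan-3-ol | COc1cc(CC[C@H](O)CC(OC)OC)ccc1OCc1ccccc1
F3 | step 5 | (3S)-1-[4-(benzyloxy)-3-methoxyphenyl]-5,5-dimethoxypentan-3-yl bromoacetate | COc1cc(CC[C@H](OC(=O)CBr)CC(OC)OC)ccc1OCc1ccccc1
F4 | step 6 | (3S)-1-[4-(benzyloxy)-3-methoxyphenyl]hex-5-en-3-yl prop-2-enoate | COc1cc(CC[C@H](OC(=O)C=C)CC=C)ccc1OCc1ccccc1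
F5 | step 6 | (6S)-6-{2-[4-(benzyloxy)-3-methoxyphenyl]ethyl}-5,6-dihydro-2H-pyran-2-one | COc1cc(CC[C@H]2CC=CC(=O)O2)ccc1OCc1ccccc1
F6 | step 6 | (6S)-6-{2-[4-(benzyloxy)-3-methoxyphenyl]ethyl}-3,4-epoxytetrahydro-2H-pyran-2-one, epoxide oxygen trans to the C6 side chain | COc1cc(CC[C@H]2C[C@@H]3O[C@@H]3C(=O)O2)ccc1OCc1ccccc1
F7 | step 9 | (3S,5S)-7-[4-(benzyloxy)-3-methoxyphenyl]-3-[(tert-butyldimethylsilyl)oxy]-5-hydroxy-N-methoxy-N-methylheptanamide | COc1cc(CC[C@H](O)C[C@H](O[Si](C)(C)C(C)(C)C)CC(=O)N(C)OC)ccc1OCc1ccccc1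
F8 | step 9 | (3S,5S)-7-[4-(benzyloxy)-3-methoxyphenyl]-3-[(tert-butyldimethylsilyl)oxy]-N-methoxy-N-methyl-5-[(triethylsilyl)oxy]heptanamide | COc1cc(CC[C@H](O[Si](CC)(CC)CC)C[C@H](O[Si](C)(C)C(C)(C)C)CC(=O)N(C)OC)ccc1OCc1ccccc1
F9 | step 9 | (3S,5S)-1,7-bis[4-(benzyloxy)-3-methoxyphenyl]-3-[(tert-butyldimethylsilyl)oxy]-5-[(triethylsilyl)oxy]heptan-1-one | COc1cc(CC[C@H](O[Si](CC)(CC)CC)C[C@H](O[Si](C)(C)C(C)(C)C)CC(=O)c2ccc(OCc3ccccc3)c(OC)c2)ccc1OCc1ccccc1
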